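(The earlier runs and the new flask were generated by integration for substances that don't exist, noise included.)

If you dose the starting material to spare it the early loss, as you suspect, count what the partner turns over before you trust the gain. Here are the flasks and the runs.

| flask | starting material | partner | remark | time |
|---|---|---|---|---|
| autumn | 20 mM | 18 mM | run made earlier |  |
| spring | 10 mM | 18 mM | run made earlier |  |
| dusk | 15 mM | 18 mM | run made earlier |  |
| south-east | 20 mM | 18.0 mM | everything together at the start | 20 h |
| east | 20 mM (in portions, 3, over 15 h) | 18.0 mM | first portion at the start, last at 15 h | 20 h |
| south | 20 mM (fed, over 15 h) | 18.0 mM | all else is in the flask from the start; the feed brings no volume worth counting | 20 h |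
| north-east | 20 mM | 18.0 mM (fed, over 15 h) | all else is in the flask from the start; the feed brings no volume worth counting | 20 h |

- autumn (time / h: target / %, starting material / %): 1.00: 12, 61; 3.00: 30, 40; 6.00: 41, 31; 8.00: 40, 25; 12.0: 46, 25
- spring (time / h: target / %, starting material / %): 4.00: 39, 38; 8.00: 51, 27; 12.0: 56, 23; 15.0: 58, 20; 20.0: 62, 17
- dusk (time / h: target / %, starting material / %): 4.00: 36, 38; 8.00: 49, 31; 12.0: 50, 22; 15.0: 54, 19; 20.0: 52, 19

(standard deviation of a reading: 1.5 percentage points)



- the flask with the highest amount of target, in percent of the starting material charged ("all alike" if they lie within 1.5 percentage points) (south-east / east / south / north-east / all alike)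
- final target, as a percentage of the starting material charged, in south-east
- final target, as a percentage of the starting material charged, in east
- final target, as a percentage of the starting material charged, in south
- final target, as a percentage of the starting material charged, in north-east

The spring run makes 6.20 mM of target from 18 mM of partner by 20.0 h, or 0.344 per partner charged. I call this the partner turnover: target formed per partner charged, both in mM, a reading with its scatter. The dusk run reads 0.433 at 20.0 h, and the autumn run reads 0.511 at 12.0 h, so across these readings the same [partner] turns over more as the starting material charged rises.

By charge, partner is the limiting reagent in the four new flasks, 18.0 mM against 20 mM. South-east has the autumn charges, so I expect about the autumn reading of 46%, taken at 12.0 h. East begins with a portion of 6.67 mM, less than the spring charge, and south begins from nothing. I therefore give both the spring turnover, which makes 31.0% of the charge. No earlier run feeds the partner, so I give no number for north-east.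

The forecast differs from my count. It names east and gives 47% for south-east, 53% for east, 52% for south and 38% for north-east. Its ground: “Dosing the starting material avoids most of the early loss”.

The flasks give south-east as the best, with 46.5% there, 29.4% in east, 26.4% in south and 34.8% in north-east.

    partner → second intermediate (k = 0.00300 s⁻¹)
    open intermediate + second intermediate → target (k = 0.0120 M⁻¹ s⁻¹)
    starting material ⇌ open intermediate (K = 0.380, k = 6.40 × 10⁻⁴ s⁻¹)
    target → over-reaction product (k = 2.10 × 10⁻⁷ s⁻¹)
    second intermediate → side product (k = 3.20 × 10⁻⁵ s⁻¹)
    2 open intermediate → homo product (k = 0.00800 M⁻¹ s⁻¹)

As turnovers, south-east reaches 0.517, east 0.327 and south 0.293, the last below the spring reading of 0.344. In south at 20.0 h, side product holds 12.4 mM of the 18.0 mM of partner. Now take a neighbour of south charged with 4.5 mM of partner. The spring turnover gives 7.74% of the starting material charged. That neighbour ends with 7.40% of target, with starting material at 38.7%.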